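## Retrosynthetic overview

1. Ring E of the target is closed last, by a domino enyne ring-closing metathesis/cross-metathesis with methyl vinyl ketone on alcohol 28; 28 comes from Diels–Alder adduct 26 by a singlet-oxygen ene reaction (1'-OH, C2'=C3').
2. 26 (ring C and the spiro centre C11) ⇐ "ortho", carbonyl-exo Diels–Alder reaction of dienone 16 (upper unit, 10S) with methylene lactone 25 (lower unit, 10R), which has no diene and can only be the dienophile.
3. 16 ⇐ domino enyne ring-closing metathesis/cross-metathesis (ring B) of enyne lactone 13; 13 and 25 are C10 epimers made in parallel by the same six steps.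
4. Each enyne lactone ⇐ Mannich methylenation and trans conjugate allylation of a butenolide ⇐ asymmetric propiolate addition and semi-hydrogenation ⇐ β-alkynyl aldehyde ⇐ crotonaldehyde + silylacetylene.
5. Ring order: lactones A and D, ring B (metathesis), ring C (Diels–Alder), ring E (metathesis).

Numbering used below: xanthanolide numbering; primed locants are the upper (diene-derived) unit, unprimed the lower unit. Rings: A upper lactone, B upper seven-membered ring, C cyclohexene, D spiro lactone, E lower cycloheptene.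

Assumption: the ligand enantiomers named in steps 1, 2, 8 and 9 are taken to be the ones that give the drawn configurations; if the sense of induction is the opposite, the mirror-image ligand is used.

## Route

**Branch A (upper unit, 10S)**

Step 1
Reactants: 1 (E)-but-2-enal; 2 ethynyltri(propan-2-yl)silane
Product: 3 (3S)-3-methyl-5-[tri(propan-2-yl)silyl]pent-4-ynal
Conditions: [Rh(OAc)(C2H4)2]2 (2.5 mol%), (R)-DTBM-SEGPHOS (6 mol%), MeOH, 40 °C
Reagents that add atoms: none
Why: Rh-catalysed asymmetric conjugate alkynylation of the enal, in which the bulky silyl group suppresses alkyne dimerisation and the chiral bisphosphine sets C10 (S).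

Step 2
Reactants: 3 (3S)-3-methyl-5-[tri(propan-2-yl)silyl]pent-4-ynal; 4 methyl prop-2-ynoate
Product: 5 methyl (4R,6S)-4-hydroxy-6-methyl-8-[tri(propan-2-yl)silyl]octa-2,7-diynoate
Conditions: (S,S)-ProPhenol (10 mol%), Me2Zn (3 equiv), Ph3P=O (20 mol%), PhMe, 4 °C; aq NH4Cl
Reagents that add atoms: none
Why: Zn–ProPhenol-catalysed asymmetric alkynylation of the aldehyde, where the dinuclear zinc catalyst and not the remote C10 centre selects the aldehyde face and sets C8 (R).

Step 3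
Reactants: 5 methyl (4R,6S)-4-hydroxy-6-methyl-8-[tri(propan-2-yl)silyl]octa-2,7-diynoate
Product: 7 (5R)-5-{(2S)-2-methyl-4-[tri(propan-2-yl)silyl]but-3-yn-1-yl}furan-2(5H)-one, via Z-hydroxy enoate 6 (not isolated)
Conditions: H2 (1 atm), Pd/CaCO3 poisoned with Pb(OAc)2, quinoline, EtOAc, 23 °C; then PPTS (cat.), CH2Cl2, 23 °C
Reagents that add atoms: none
Why: Lindlar-type cis semi-hydrogenation of the activated ynoate (the hindered silyl alkyne is much slower) gives the Z-γ-hydroxy enoate, which lactonises to the butenolide without touching C8 or C10.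

Step 4
Reactants: 7 (5R)-5-{(2S)-2-methyl-4-[tri(propan-2-yl)silyl]but-3-yn-1-yl}furan-2(5H)-one; 8 allylmagnesium bromide (CH2=CHCH2MgBr)
Product: 10 (3R,4S,5R)-3-[(dimethylamino)methyl]-5-{(2S)-2-methyl-4-[tri(propan-2-yl)silyl]but-3-yn-1-yl}-4-(prop-2-en-1-yl)oxolan-2-one, via silyl ketene acetal 9 (not isolated)
Conditions: CuBr·SMe2 (20 mol%), TMSCl (2 equiv), THF, −78 °C; then [CH2=NMe2]I, −78 → 23 °C
Reagents that add atoms: Eschenmoser's salt (N,N-dimethylmethyleneiminium iodide), C=[N+](C)C.[I-]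
Why: Copper-catalysed, TMSCl-accelerated conjugate allylation occurs anti to the γ-substituent of the butenolide (sets C7, 4,5-trans), and the silyl ketene acetal is trapped in a Mannich reaction.

Step 5
Reactants: 10 (3R,4S,5R)-3-[(dimethylamino)methyl]-5-{(2S)-2-methyl-4-[tri(propan-2-yl)silyl]but-3-yn-1-yl}-4-(prop-2-en-1-yl)oxolan-2-one
Product: 11 (3R,4S,5R)-3-[(dimethylamino)methyl]-5-[(2S)-2-methylbut-3-yn-1-yl]-4-(prop-2-en-1-yl)oxolan-2-one
Conditions: TBAF (1.2 equiv), THF, 0 → 23 °C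
Reagents that add atoms: none
Why: Fluoride-mediated C–Si cleavage frees the terminal alkyne while the base-sensitive methylene lactone is still masked as its Mannich base.

Step 6
Reactants: 11 (3R,4S,5R)-3-[(dimethylamino)methyl]-5-[(2S)-2-methylbut-3-yn-1-yl]-4-(prop-2-en-1-yl)oxolan-2-one
Product: 13 (4S,5R)-3-methylidene-5-[(2S)-2-methylbut-3-yn-1-yl]-4-(prop-2-en-1-yl)oxolan-2-one, via ammonium iodide 12 (not isolated)
Conditions: MeI (10 equiv), MeOH, 23 °C; then NaHCO3, EtOAc/H2O, 23 °C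
Reagents that add atoms: none
Why: Quaternisation followed by Hofmann-type (E1cB) elimination of trimethylamine gives the α-methylene lactone and removes the inconsequential C11 stereocentre.

Step 7
Reactants: 13 (4S,5R)-3-methylidene-5-[(2S)-2-methylbut-3-yn-1-yl]-4-(prop-2-en-1-yl)oxolan-2-one; 14 but-3-en-2-one
Product: 16 (3aS,7S,8aR)-7-methyl-3-methylidene-6-[(1E)-3-oxobut-1-en-1-yl]-3,3a,4,7,8,8a-hexahydro-2H-cyclohepta[b]furan-2-one, via ring-closed triene 15 (not isolated)
Conditions: second-generation Hoveyda–Grubbs catalyst RuCl2(H2IMes)(=CH-C6H4-2-OiPr) (10 mol%), 14 (5 equiv), CH2Cl2, 40 °C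
Reagents that add atoms: none
Why: Domino ring-closing enyne metathesis (exo mode, closes seven-membered ring B with the C1=C5 alkene and a 1-vinyl group) and E-selective cross-metathesis with the enone, leaving the electron-poor 1,1-disubstituted methylene lactone untouched.

**Branch B (lower unit, 10R)**

Step 8
Reactants: 1 (E)-but-2-enal; 2 ethynyltri(propan-2-yl)silane
Product: 17 (3R)-3-methyl-5-[tri(propan-2-yl)silyl]pent-4-ynal
Conditions: [Rh(OAc)(C2H4)2]2 (2.5 mol%), (S)-DTBM-SEGPHOS (6 mol%), MeOH, 40 °C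
Reagents that add atoms: none
Why: The same Rh-catalysed asymmetric conjugate alkynylation with the mirror-image ligand sets C10 (R).

Step 9
Reactants: 17 (3R)-3-methyl-5-[tri(propan-2-yl)silyl]pent-4-ynal; 4 methyl prop-2-ynoate
Product: 18 methyl (4R,6R)-4-hydroxy-6-methyl-8-[tri(propan-2-yl)silyl]octa-2,7-diynoate
Conditions: (S,S)-ProPhenol (10 mol%), Me2Zn (3 equiv), Ph3P=O (20 mol%), PhMe, 4 °C; aq NH4Cl
Reagents that add atoms: none
Why: Catalyst-controlled Zn–ProPhenol asymmetric alkynylation with the same ligand as in step 2 gives the same C8 (R) configuration beside the epimeric C10.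

Step 10
Reactants: 18 methyl (4R,6R)-4-hydroxy-6-methyl-8-[tri(propan-2-yl)silyl]octa-2,7-diynoate
Product: 20 (5R)-5-{(2R)-2-methyl-4-[tri(propan-2-yl)silyl]but-3-yn-1-yl}furan-2(5H)-one, via Z-hydroxy enoate 19 (not isolated)
Conditions: H2 (1 atm), Pd/CaCO3 poisoned with Pb(OAc)2, quinoline, EtOAc, 23 °C; then PPTS (cat.), CH2Cl2, 23 °C
Reagents that add atoms: none
Why: Lindlar-type cis semi-hydrogenation of the ynoate and lactonisation of the Z-hydroxy enoate, as in step 3.

Step 11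
Reactants: 20 (5R)-5-{(2R)-2-methyl-4-[tri(propan-2-yl)silyl]but-3-yn-1-yl}furan-2(5H)-one; 8 allylmagnesium bromide (CH2=CHCH2MgBr)
Product: 22 (3R,4S,5R)-3-[(dimethylamino)methyl]-5-{(2R)-2-methyl-4-[tri(propan-2-yl)silyl]but-3-yn-1-yl}-4-(prop-2-en-1-yl)oxolan-2-one, via silyl ketene acetal 21 (not isolated)
Conditions: CuBr·SMe2 (20 mol%), TMSCl (2 equiv), THF, −78 °C; then [CH2=NMe2]I, −78 → 23 °C
Reagents that add atoms: Eschenmoser's salt (N,N-dimethylmethyleneiminium iodide), C=[N+](C)C.[I-]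
Why: Copper-catalysed conjugate allylation anti to the γ-substituent sets C7 (trans), followed by Mannich trapping of the silyl ketene acetal.

Step 12
Reactants: 22 (3R,4S,5R)-3-[(dimethylamino)methyl]-5-{(2R)-2-methyl-4-[tri(propan-2-yl)silyl]but-3-yn-1-yl}-4-(prop-2-en-1-yl)oxolan-2-one
Product: 23 (3R,4S,5R)-3-[(dimethylamino)methyl]-5-[(2R)-2-methylbut-3-yn-1-yl]-4-(prop-2-en-1-yl)oxolan-2-one
Conditions: TBAF (1.2 equiv), THF, 0 → 23 °C
Reagents that add atoms: none
Why: Fluoride-mediated desilylation of the alkyne on the amine-masked lactone.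

Step 13
Reactants: 23 (3R,4S,5R)-3-[(dimethylamino)methyl]-5-[(2R)-2-methylbut-3-yn-1-yl]-4-(prop-2-en-1-yl)oxolan-2-one
Product: 25 (4S,5R)-3-methylidene-5-[(2R)-2-methylbut-3-yn-1-yl]-4-(prop-2-en-1-yl)oxolan-2-one, via ammonium iodide 24 (not isolated)
Conditions: MeI (10 equiv), MeOH, 23 °C; then NaHCO3, EtOAc/H2O, 23 °C
Reagents that add atoms: none
Why: Quaternisation and Hofmann-type elimination give the α-methylene lactone dienophile, which has no diene.

**Union and completion**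

Step 14
Reactants: 16 (3aS,7S,8aR)-7-methyl-3-methylidene-6-[(1E)-3-oxobut-1-en-1-yl]-3,3a,4,7,8,8a-hexahydro-2H-cyclohepta[b]furan-2-one; 25 (4S,5R)-3-methylidene-5-[(2R)-2-methylbut-3-yn-1-yl]-4-(prop-2-en-1-yl)oxolan-2-one
Product: 26 Diels–Alder adduct (rings A to D: cyclohexene ring C with C1'=C2' and 3'-acetyl; C13 bonded to C5'; C11 spiro to lactone D; the lower unit keeps its 7-allyl and 8-[(2R)-2-methylbut-3-ynyl] groups; H-3', H-5' and the lactone carbonyl C12 on one face of ring C)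
Conditions: neat in 25 (4 equiv), BHT (5 mol%), 100 °C, 48 h, sealed tube
Reagents that add atoms: none
Why: Thermal intermolecular Diels–Alder reaction in which the excess, diene-free 25 is the only dienophile present in quantity, the acetyl-bearing terminus C3' bonds to C11 ("ortho" orientation) through the carbonyl-exo transition state typical of α-methylene γ-lactones, on the lactone face anti to the C7 allyl group and on the diene face anti to the pseudo-axial H-10', which sets C3', C5' and the spiro centre C11.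

Step 15
Reactants: 26 Diels–Alder adduct
Product: 28 tertiary allylic alcohol (as 26 but with 1'-OH cis to H-5' and the alkene moved to C2'=C3' in conjugation with the acetyl group), via hydroperoxide 27 (not isolated)
Conditions: O2, tetraphenylporphyrin (1 mol%), visible light, CH2Cl2, 0 °C; then PPh3 (1.1 equiv), 0 °C
Reagents that add atoms: dioxygen, O=O
Why: Schenck ene reaction of singlet oxygen with the only electron-rich trisubstituted alkene removes the doubly activated H-3' suprafacially, so oxygen is delivered to C1' on the face of H-3' and H-5' and the conjugated enone forms, and the hydroperoxide is then reduced by the phosphine.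

Step 16
Reactants: 28 tertiary allylic alcohol; 14 but-3-en-2-one
Product: 30 target CNP0168949.3, via ring-closed triene 29 (not isolated)
Conditions: second-generation Hoveyda–Grubbs catalyst RuCl2(H2IMes)(=CH-C6H4-2-OiPr) (15 mol%), 14 (10 equiv), CH2Cl2, 40 °C
Reagents that add atoms: none
Why: Domino ring-closing enyne metathesis between the C7 allyl group and the terminal alkyne closes seven-membered ring E (C1=C5), and cross-metathesis of the new vinyl group with the enone gives the E-dienone, while the methylene lactone and the trisubstituted enone do not react.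

## Compound list

1 | (E)-but-2-enal (crotonaldehyde) | C/C=C/C=O | starting material
2 | ethynyltri(propan-2-yl)silane | C#C[Si](C(C)C)(C(C)C)C(C)C | starting material
3 | (3S)-3-methyl-5-[tri(propan-2-yl)silyl]pent-4-ynal | O=CC[C@H](C)C#C[Si](C(C)C)(C(C)C)C(C)C | intermediate
4 | methyl prop-2-ynoate (methyl propiolate) | COC(=O)C#C | starting material
5 | methyl (4R,6S)-4-hydroxy-6-methyl-8-[tri(propan-2-yl)silyl]octa-2,7-diynoate | COC(=O)C#C[C@H](O)C[C@H](C)C#C[Si](C(C)C)(C(C)C)C(C)C | intermediate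
6 | methyl (2Z,4R,6S)-4-hydroxy-6-methyl-8-[tri(propan-2-yl)silyl]oct-2-en-7-ynoate | COC(=O)/C=C\[C@H](O)C[C@H](C)C#C[Si](C(C)C)(C(C)C)C(C)C | intermediate (not isolated)
7 | (5R)-5-{(2S)-2-methyl-4-[tri(propan-2-yl)silyl]but-3-yn-1-yl}furan-2(5H)-one | O=C1C=C[C@@H](C[C@H](C)C#C[Si](C(C)C)(C(C)C)C(C)C)O1 | intermediate
8 | allylmagnesium bromide | C=CC[Mg]Br | starting material
9 | trimethyl{[(4S,5R)-5-{(2S)-2-methyl-4-[tri(propan-2-yl)silyl]but-3-yn-1-yl}-4-(prop-2-en-1-yl)-4,5-dihydrofuran-2-yl]oxy}silane | C[Si](C)(C)OC1=C[C@H](CC=C)[C@@H](C[C@H](C)C#C[Si](C(C)C)(C(C)C)C(C)C)O1 | intermediate (not isolated)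
10 | (3R,4S,5R)-3-[(dimethylamino)methyl]-5-{(2S)-2-methyl-4-[tri(propan-2-yl)silyl]but-3-yn-1-yl}-4-(prop-2-en-1-yl)oxolan-2-one | O=C1O[C@H](C[C@H](C)C#C[Si](C(C)C)(C(C)C)C(C)C)[C@@H](CC=C)[C@@H]1CN(C)C | intermediate
11 | (3R,4S,5R)-3-[(dimethylamino)methyl]-5-[(2S)-2-methylbut-3-yn-1-yl]-4-(prop-2-en-1-yl)oxolan-2-one | O=C1O[C@H](C[C@H](C)C#C)[C@@H](CC=C)[C@@H]1CN(C)C | intermediate
12 | trimethyl{[(3R,4S,5R)-5-[(2S)-2-methylbut-3-yn-1-yl]-2-oxo-4-(prop-2-en-1-yl)oxolan-3-yl]methyl}ammonium iodide | O=C1O[C@H](C[C@H](C)C#C)[C@@H](CC=C)[C@@H]1C[N+](C)(C)C.[I-] | intermediate (not isolated)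
13 | (4S,5R)-3-methylidene-5-[(2S)-2-methylbut-3-yn-1-yl]-4-(prop-2-en-1-yl)oxolan-2-one | O=C1O[C@H](C[C@H](C)C#C)[C@@H](CC=C)C1=C | intermediate
14 | but-3-en-2-one (methyl vinyl ketone) | C=CC(C)=O | starting material
15 | (3aS,7S,8aR)-6-ethenyl-7-methyl-3-methylidene-3,3a,4,7,8,8a-hexahydro-2H-cyclohepta[b]furan-2-one | C=C1C(=O)O[C@@H]2C[C@H](C)C(C=C)=CC[C@@H]12 | intermediate (not isolated)
16 | (3aS,7S,8aR)-7-methyl-3-methylidene-6-[(1E)-3-oxobut-1-en-1-yl]-3,3a,4,7,8,8a-hexahydro-2H-cyclohepta[b]furan-2-one | C=C1C(=O)O[C@@H]2C[C@H](C)C(/C=C/C(C)=O)=CC[C@@H]12 | intermediate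
17 | (3R)-3-methyl-5-[tri(propan-2-yl)silyl]pent-4-ynal | O=CC[C@@H](C)C#C[Si](C(C)C)(C(C)C)C(C)C | intermediate
18 | methyl (4R,6R)-4-hydroxy-6-methyl-8-[tri(propan-2-yl)silyl]octa-2,7-diynoate | COC(=O)C#C[C@H](O)C[C@@H](C)C#C[Si](C(C)C)(C(C)C)C(C)C | intermediate
19 | methyl (2Z,4R,6R)-4-hydroxy-6-methyl-8-[tri(propan-2-yl)silyl]oct-2-en-7-ynoate | COC(=O)/C=C\[C@H](O)C[C@@H](C)C#C[Si](C(C)C)(C(C)C)C(C)C | intermediate (not isolated)
20 | (5R)-5-{(2R)-2-methyl-4-[tri(propan-2-yl)silyl]but-3-yn-1-yl}furan-2(5H)-one | O=C1C=C[C@@H](C[C@@H](C)C#C[Si](C(C)C)(C(C)C)C(C)C)O1 | intermediate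
21 | trimethyl{[(4S,5R)-5-{(2R)-2-methyl-4-[tri(propan-2-yl)silyl]but-3-yn-1-yl}-4-(prop-2-en-1-yl)-4,5-dihydrofuran-2-yl]oxy}silane | C[Si](C)(C)OC1=C[C@H](CC=C)[C@@H](C[C@@H](C)C#C[Si](C(C)C)(C(C)C)C(C)C)O1 | intermediate (not isolated)
22 | (3R,4S,5R)-3-[(dimethylamino)methyl]-5-{(2R)-2-methyl-4-[tri(propan-2-yl)silyl]but-3-yn-1-yl}-4-(prop-2-en-1-yl)oxolan-2-one | O=C1O[C@H](C[C@@H](C)C#C[Si](C(C)C)(C(C)C)C(C)C)[C@@H](CC=C)[C@@H]1CN(C)C | intermediate
23 | (3R,4S,5R)-3-[(dimethylamino)methyl]-5-[(2R)-2-methylbut-3-yn-1-yl]-4-(prop-2-en-1-yl)oxolan-2-one | O=C1O[C@H](C[C@@H](C)C#C)[C@@H](CC=C)[C@@H]1CN(C)C | intermediate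
24 | trimethyl{[(3R,4S,5R)-5-[(2R)-2-methylbut-3-yn-1-yl]-2-oxo-4-(prop-2-en-1-yl)oxolan-3-yl]methyl}ammonium iodide | O=C1O[C@H](C[C@@H](C)C#C)[C@@H](CC=C)[C@@H]1C[N+](C)(C)C.[I-] | intermediate (not isolated)
25 | (4S,5R)-3-methylidene-5-[(2R)-2-methylbut-3-yn-1-yl]-4-(prop-2-en-1-yl)oxolan-2-one | O=C1O[C@H](C[C@@H](C)C#C)[C@@H](CC=C)C1=C | intermediate
26 | Diels–Alder adduct of 16 and 25 (C1'=C2', 3'-acetyl, spiro C11; lower unit is the open enyne lactone) | C=C1C(=O)O[C@@H]2C[C@H](C)C3=C[C@H](C(C)=O)[C@]4(C[C@@H]3C[C@@H]12)C(=O)O[C@H](C[C@@H](C)C#C)[C@H]4CC=C | intermediate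
27 | 1'-hydroperoxide (C2'=C3' enone, 1'-OOH cis to H-5'; lower unit open enyne lactone) | C=C1C(=O)O[C@@H]2C[C@H](C)[C@]3(OO)C=C(C(C)=O)[C@]4(C[C@@H]3C[C@@H]12)C(=O)O[C@H](C[C@@H](C)C#C)[C@H]4CC=C | intermediate (not isolated)
28 | 1'-alcohol (C2'=C3' enone, 1'-OH cis to H-5'; lower unit open enyne lactone) | C=C1C(=O)O[C@@H]2C[C@H](C)[C@]3(O)C=C(C(C)=O)[C@]4(C[C@@H]3C[C@@H]12)C(=O)O[C@H](C[C@@H](C)C#C)[C@H]4CC=C | intermediate
29 | ring-E-closed triene (as the target, but C1 carries a vinyl group in place of the 3-oxobutenyl chain) | C=C1C(=O)O[C@@H]2C[C@H](C)[C@]3(O)C=C(C(C)=O)[C@]4(C[C@@H]3C[C@@H]12)C(=O)O[C@@H]1C[C@@H](C)C(C=C)=CC[C@H]14 | intermediate (not isolated)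
30 | CNP0168949.3 | C=C1C(=O)O[C@@H]2C[C@H](C)[C@]3(O)C=C(C(C)=O)[C@]4(C[C@@H]3C[C@@H]12)C(=O)O[C@@H]1C[C@@H](C)C(/C=C/C(C)=O)=CC[C@H]14 | target

## Step count and risks

Total step count: 16 (branch A 7 steps, branch B 6 steps, union and completion 3 steps).
Longest linear sequence: 10 steps (steps 1–7, then 14–16), which is 10/16 of the total.

The three steps most likely to fail:

**Step 14 (cross Diels–Alder).** Both partners are electron-poor, 16 can also dimerise with itself, and the facial preference of the 10-epi diene is not reinforced by an axial methyl group. The fallback masks the dienophile of the diene partner. It sets out from 11: enyne ring-closing metathesis of 11 (as its camphorsulfonate salt, same Ru catalyst) gives the ring-closed triene amine F1, and cross-metathesis with 14 in the same flask gives the amine-masked dienone F2, whose lactone cannot act as a dienophile. F2 and 25 (1.5 equiv) are combined at 12 kbar in CH2Cl2 at 25 °C to give the amine-masked cycloadduct F3. MeI then gives the ammonium iodide F4, and NaHCO3 releases the methylene lactone, which is 26, where the route is rejoined.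

**Step 15 (singlet-oxygen ene reaction).** Abstraction of H-5' in place of H-3' would put oxygen on C2', and the hydroperoxide may be reduced incompletely. The fallback replaces the ene reaction by epoxidation and base-induced opening. It sets out from 26: buffered mCPBA (NaHCO3, CH2Cl2, 0 °C) epoxidises the only electron-rich alkene from the open face (the side of H-3' and H-5'; the other face carries the acetyl group and C6') to give the 1',2'-epoxide F5. Et3N in CH2Cl2 then opens this β,γ-epoxy ketone by E1cB elimination to the γ-hydroxy enone, which is 28, where the route is rejoined.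

**Step 16 (domino metathesis on the dimer).** The enyne sits next to the quaternary spiro centre in a polyfunctional substrate, and the Ru carbene may be lost in unproductive paths. The fallback closes ring E before the cycloaddition. It sets out from 25: the domino metathesis of step 7 applied to 25 and 14 gives, through the ring-closed triene F6, the complete lower monomer F7. F7 is added slowly at 100 °C to an excess (3 equiv) of the amine-masked diene F2 (made from 11 as in the fallback for step 14), so that F7 meets a diene that has no dienophile, giving the amine-masked dimer F8. MeI gives the ammonium iodide F9, and NaHCO3 gives the deoxy dimer F10. The singlet-oxygen ene reaction of step 15 on the non-conjugated C1'=C2' alkene gives the hydroperoxide F11, and PPh3 reduces it to 30, where the route ends.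

## Further compounds

F1 | step 14 | (3R,3aS,7S,8aR)-3-[(dimethylamino)methyl]-6-ethenyl-7-methyl-3,3a,4,7,8,8a-hexahydro-2H-cyclohepta[b]furan-2-one | CN(C)C[C@@H]1C(=O)O[C@@H]2C[C@H](C)C(C=C)=CC[C@@H]12
F2 | step 14 | (3R,3aS,7S,8aR)-3-[(dimethylamino)methyl]-7-methyl-6-[(1E)-3-oxobut-1-en-1-yl]-3,3a,4,7,8,8a-hexahydro-2H-cyclohepta[b]furan-2-one | CN(C)C[C@@H]1C(=O)O[C@@H]2C[C@H](C)C(/C=C/C(C)=O)=CC[C@@H]12
F3 | step 14 | amine-masked cycloadduct (26 with the upper methylidene replaced by H and CH2NMe2 at C11') | CN(C)C[C@@H]1C(=O)O[C@@H]2C[C@H](C)C3=C[C@H](C(C)=O)[C@]4(C[C@@H]3C[C@@H]12)C(=O)O[C@H](C[C@@H](C)C#C)[C@H]4CC=C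
F4 | step 14 | trimethylammonium iodide of F3 | C[N+](C)(C)C[C@@H]1C(=O)O[C@@H]2C[C@H](C)C3=C[C@H](C(C)=O)[C@]4(C[C@@H]3C[C@@H]12)C(=O)O[C@H](C[C@@H](C)C#C)[C@H]4CC=C.[I-]
F5 | step 15 | 1',2'-epoxide of 26 (oxygen on the face of H-3' and H-5') | C=C1C(=O)O[C@@H]2C[C@H](C)[C@@]35O[C@H]5[C@H](C(C)=O)[C@]4(C[C@@H]3C[C@@H]12)C(=O)O[C@H](C[C@@H](C)C#C)[C@H]4CC=C
F6 | step 16 | (3aS,7R,8aR)-6-ethenyl-7-methyl-3-methylidene-3,3a,4,7,8,8a-hexahydro-2H-cyclohepta[b]furan-2-one | C=C1C(=O)O[C@@H]2C[C@@H](C)C(C=C)=CC[C@@H]12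
F7 | step 16 | (3aS,7R,8aR)-7-methyl-3-methylidene-6-[(1E)-3-oxobut-1-en-1-yl]-3,3a,4,7,8,8a-hexahydro-2H-cyclohepta[b]furan-2-one | C=C1C(=O)O[C@@H]2C[C@@H](C)C(/C=C/C(C)=O)=CC[C@@H]12
F8 | step 16 | amine-masked dimer (cycloadduct of F2 and F7; CH2NMe2 and H at C11', ring E complete) | CN(C)C[C@@H]1C(=O)O[C@@H]2C[C@H](C)C3=C[C@H](C(C)=O)[C@]4(C[C@@H]3C[C@@H]12)C(=O)O[C@@H]1C[C@@H](C)C(/C=C/C(C)=O)=CC[C@H]14
F9 | step 16 | trimethylammonium iodide of F8 | C[N+](C)(C)C[C@@H]1C(=O)O[C@@H]2C[C@H](C)C3=C[C@H](C(C)=O)[C@]4(C[C@@H]3C[C@@H]12)C(=O)O[C@@H]1C[C@@H](C)C(/C=C/C(C)=O)=CC[C@H]14.[I-]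
F10 | step 16 | deoxy dimer (target without the 1'-OH; C1'=C2' alkene, H and acetyl at C3') | C=C1C(=O)O[C@@H]2C[C@H](C)C3=C[C@H](C(C)=O)[C@]4(C[C@@H]3C[C@@H]12)C(=O)O[C@@H]1C[C@@H](C)C(/C=C/C(C)=O)=CC[C@H]14
F11 | step 16 | 1'-hydroperoxide corresponding to 30 | C=C1C(=O)O[C@@H]2C[C@H](C)[C@]3(OO)C=C(C(C)=O)[C@]4(C[C@@H]3C[C@@H]12)C(=O)O[C@@H]1C[C@@H](C)C(/C=C/C(C)=O)=CC[C@H]14
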